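## The problem

The target 21 is a trans-2-aryl-3-methyl-2,3-dihydrobenzofuran neolignan. Ring A (C3a to C7a) is fused to the dihydrofuran ring B (O1, C2, C3) and carries an (E)-propenyl group at C5 and a methoxy group at C7. Ring C, a 3-hydroxy-4,5-dimethoxyphenyl group, sits on C2, and a methyl group on C3. The only stereocentres are the neighbouring C2 (S) and C3 (S), trans across ring B. They can be set together in an open-chain precursor, or one can steer the other during ring closure. C2 is a benzylic ether carbon activated by the para methoxy group of ring C, so it ionises and epimerises under acid, and C3 is benzylic and must not pass through an enolisable or cationic stage once set. The propenyl styrene does not tolerate acid, electrophilic halogen, hydrogenation, carbenes or alkyllithiums, and the benzylic C2–O bond forbids hydrogenolysis. The free phenol of ring C has to be told apart from the C7 oxygen, which ends as a methyl ether. The feature that invites an unusual closure is the pair of neighbouring oxygens on ring A, O1 on C7a and the methoxy oxygen on C7, directly beside the C3a carbon that holds the side chain. An aryne C7a≡C7 delivers exactly this pattern when it takes a nucleophile at one end and an electrophile at the other, and the oxygen on C2 can be that nucleophile through a five-membered ring.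

## Retrosynthesis

**From 21 back to 19.** The O–Si bond of silyl ether 20 and then the C7 O–CH3 bond are cut, leading to the C7 phenol 19. This order solves the differentiation of the two phenolic oxygens: the ring C oxygen travels as a triisopropylsilyl ether from the start of its fragment, and the C7 oxygen appears as the only free phenol. The forward steps ask only that a carbonate methylation spares an aryl silyl ether and that fluoride spares the styrene and the benzylic ether.

**From 19 back to 14 (the central cut).** Ring B is opened at O1–C7a and the C7–O bond is cut with it. This leads through the C7 aryllithium 17 and the aryne 16 to the open-chain fluoroarene alcohol 14. Three points speak for this cut against its neighbours: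
- Cutting O1–C2 would need inversion or ionisation at the labile benzylic centre.
- Cutting C3a–C3 or C2–C3 would create a stereocentre while the ring closes.
- The O1–C7a cut touches neither C2 nor C3, because the oxygen is arylated with retention of its C–O bond.

The precursor is much simpler: ring A of 14 carries no oxygen, only one fluorine and the propenyl group, and both stereocentres sit in an open chain. The forward reaction must remove the single hydrogen ortho to fluorine, lose lithium fluoride, let the C2 alkoxide add to C7a, and keep the C7 carbanion alive until it is borylated and oxidised. The propenyl group is kept in 14 because the base is a hindered lithium amide, which does not add to styrenes as alkyllithiums do.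

**From 14 back to 11.** The C3 methyl group is traced through tosylate 13 and diol 12 to the acyl carbon of imide 11. This detour costs three steps but turns the C2–C3 bond into an aldol bond. The syn relationship of 11 becomes the trans relationship of ring B because the carbinol C–O bond survives the ring closure unchanged. The forward steps are a borohydride cleavage, a selective sulfonylation and a hydride displacement, none of which touches a stereocentre.

**From 11 back to 6 and 8.** The future C2–C3 bond is cut as a syn aldol between arylacetyl imide 6 and aldehyde 8, through boron enolate 9 and aldolate 10. One auxiliary-controlled step sets both stereocentres. Setting them one after the other (for example adding an aryl nucleophile to an α-aryl carbonyl compound) would pass through a configurationally labile α-aryl intermediate. The forward reaction needs clean formation of the Z enolate and a closed transition state.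

**From 6 and 8 back to purchased materials.** Imide 6 comes from acid 3 and auxiliary 4 through mixed anhydride 5. Acid 3 comes from bromide 1 and trifluoroborate 2 by cross-coupling at the future C5. This coupling is placed first because the bromine of 1 would open a second aryne pathway under the amide base of the central step, and because 2 brings the E geometry ready-made. Aldehyde 8 is the silyl ether of phenol 7.

## Roads not taken

**Alternative 1:** The cut is C2–C3. The diazoester methyl 2-[5-bromo-2-[[3-(tert-butyldimethylsilyloxy)-4,5-dimethoxyphenyl]methoxy]-3-methoxyphenyl]-2-diazoacetate A1 would lose nitrogen on Rh2(PTTL)4, dirhodium tetrakis(N-phthaloyl-tert-leucinate). The carbene would insert into one enantiotopic benzylic C–H bond of the ring C benzyl ether on O1 and close ring B as the cis ester methyl (2S,3R)-5-bromo-2-[3-(tert-butyldimethylsilyloxy)-4,5-dimethoxyphenyl]-7-methoxy-2,3-dihydro-1-benzofuran-3-carboxylate A2.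
- Merits: the chiral source is catalytic, the C7 methoxy group is present from the start, and the reaction class is well established for this ring system. In these respects it is better than the chosen plan, which uses a stoichiometric auxiliary and a ring closure without direct precedent.
- Weak points for this target: A2 is cis, so C3 must be epimerised through the ester enolate, which sits β to the ring oxygen and can open ring B by elimination. C3 arrives as an ester and needs three further steps to become methyl. The propenyl group cannot be present beside a carbene, so bromine is carried and coupled late.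
- Comparison: the chosen plan sets against the catalytic merit that C3 is already at the methyl oxidation level before ring closure, that the trans relationship follows directly from the aldol, and that the propenyl group is installed in the first step.

**Alternative 2:** The cut is O1–C2. The precursor is (2S)-2-[5-bromo-3-methoxy-2-(methoxymethoxy)phenyl]-1-[3,4-dimethoxy-5-(methoxymethoxy)phenyl]propan-1-ol A3, as either carbinol epimer. Aqueous TsOH would remove both methoxymethyl groups and ionise the C2 hydroxyl, and the ring A phenol would capture the para-methoxy-stabilised cation to give trans 5-[(2S,3S)-5-bromo-7-methoxy-3-methyl-2,3-dihydro-1-benzofuran-2-yl]-2,3-dimethoxyphenol A4.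
- Merits: only C3 has to be set in an absolute sense, the carbinol needs no control, deprotection and ring closure share one flask, and every step is of a known type. This route is probably shorter and safer in its key step than the chosen one.
- Weak points: the trans outcome rests on a thermodynamic or kinetic preference and is not enforced. The cation lies next to the C3–H and can lose that proton to a 1,2-diarylpropene, which erases C3. The acid excludes the propenyl group, so the coupling comes last on a free phenol.
- Comparison: the chosen plan sets against the shorter route that neither stereocentre passes through a planar intermediate, that the relative configuration comes from one closed transition state, and that ring A starts from a simple monofluoroarene.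

**Alternative 3:** The cut is C3a–C3. The aryl iodide 4-[(1S)-1-[3-(tert-butyldimethylsilyloxy)-4,5-dimethoxyphenyl]prop-2-enoxy]-3-iodo-5-methoxybenzaldehyde A5 would give the C3a radical with (Me3Si)3SiH and AIBN. This radical adds 5-exo to the inner vinyl carbon, and the exocyclic radical is reduced to the C3 methyl of (2S,3S)-2-[3-(tert-butyldimethylsilyloxy)-4,5-dimethoxyphenyl]-7-methoxy-3-methyl-2,3-dihydro-1-benzofuran-5-carbaldehyde A6.
- Merits: ring A comes from a cheap, fully oxygenated iodophenol aldehyde, and the methyl group appears directly without redox adjustment. In supply of ring A this road is better.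
- Weak points: A5 is an enantiopure, doubly activated secondary ether on a phenol oxygen flanked by iodine and methoxy. Making it without ionisation, allylic transposition or loss of optical purity is the hard part. C3 is set only by substrate control in a radical step, and hydrogen transfer from the C2–H to the aryl radical competes. The aldehyde still needs an E-selective olefination.
- Comparison: the chosen plan sets against the easier ring A supply that both centres are auxiliary-controlled and that the alkene geometry is purchased.

Key step: step 8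

Assumption: the boron enolate of arylacetyl imide 6 is taken to react with the same facial sense as the corresponding propionyl imide (Z enolate, closed chair transition state), which fixes the (2S,3S) outcome from the (S)-auxiliary.

## Route

Step 1
Reactants: 1 2-(5-bromo-2-fluorophenyl)acetic acid; 2 potassium (E)-prop-1-enyltrifluoroborate
Product: 3 2-[2-fluoro-5-[(E)-prop-1-enyl]phenyl]acetic acid
Conditions: PdCl2(dppf)·CH2Cl2 (3 mol %), K2CO3, i-PrOH/H2O, 80 °C; then aq HCl
Reagents that add atoms: none
Why: Suzuki–Miyaura coupling: zerovalent palladium inserts only into the C–Br bond (C–F is inert), the alkenyl group is transferred with retention of the E geometry, and the carboxylate is a spectator under aqueous carbonate.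

Step 2
Reactants: 3 2-[2-fluoro-5-[(E)-prop-1-enyl]phenyl]acetic acid; 4 (S)-4-benzyl-1,3-oxazolidin-2-one
Product: 6 (4S)-4-benzyl-3-[2-[2-fluoro-5-[(E)-prop-1-enyl]phenyl]acetyl]-1,3-oxazolidin-2-one, via mixed pivalic anhydride 5 (not isolated)
Conditions: t-BuCOCl, Et3N, THF, −20 °C; then LiCl, 4, −20 °C to rt
Reagents that add atoms: none
Why: N-acylation of the oxazolidinone through the mixed anhydride 5 with LiCl/Et3N activation; the hindered pivaloyl carbonyl is not attacked and no strong base meets the acidic benzylic methylene.

Step 3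
Reactants: 7 3-hydroxy-4,5-dimethoxybenzaldehyde
Product: 8 3,4-dimethoxy-5-(triisopropylsilyloxy)benzaldehyde
Conditions: i-Pr3SiCl, imidazole, DMF, rt
Reagents that add atoms: chlorotri(propan-2-yl)silane, CC(C)[Si](Cl)(C(C)C)C(C)C
Why: Silylation of a phenol with a silyl chloride and imidazole; the triisopropylsilyl group is chosen because it should withstand the boron, hydride and amide reagents that follow and leaves with fluoride at the end.

Step 4
Reactants: 6 (4S)-4-benzyl-3-[2-[2-fluoro-5-[(E)-prop-1-enyl]phenyl]acetyl]-1,3-oxazolidin-2-one; 8 3,4-dimethoxy-5-(triisopropylsilyloxy)benzaldehyde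
Product: 11 (4S)-4-benzyl-3-[(2S,3S)-3-[3,4-dimethoxy-5-(triisopropylsilyloxy)phenyl]-2-[2-fluoro-5-[(E)-prop-1-enyl]phenyl]-3-hydroxypropanoyl]-1,3-oxazolidin-2-one, via dibutylboron Z-enolate 9 (not isolated), via dibutylboron aldolate 10 (not isolated)
Conditions: Bu2BOTf, i-Pr2NEt, CH2Cl2, −78 to 0 °C; 8, −78 to 0 °C; pH 7 buffer, MeOH, 30% H2O2, 0 °C
Reagents that add atoms: none
Why: Evans syn aldol: the Z enolate 9 adds to 8 through a chair Zimmerman–Traxler transition state in which the auxiliary carbonyl dipole is opposed and the benzyl group shields one enolate face, so both new stereocentres (2S,3S, syn) are set by the auxiliary in aldolate 10; buffered peroxide then frees 11.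

Step 5
Reactants: 11 (4S)-4-benzyl-3-[(2S,3S)-3-[3,4-dimethoxy-5-(triisopropylsilyloxy)phenyl]-2-[2-fluoro-5-[(E)-prop-1-enyl]phenyl]-3-hydroxypropanoyl]-1,3-oxazolidin-2-one
Product: 12 (1S,2R)-1-[3,4-dimethoxy-5-(triisopropylsilyloxy)phenyl]-2-[2-fluoro-5-[(E)-prop-1-enyl]phenyl]propane-1,3-diol
Conditions: LiBH4, MeOH (1 equiv), THF, 0 °C
Reagents that add atoms: none
Why: Reductive cleavage of the N-acyl oxazolidinone by LiBH4 gives the primary alcohol and returns auxiliary 4; no bond at either stereocentre is broken (the descriptor at the aryl-bearing carbon changes only through priorities), and the cold, fast reduction should leave no time for retro-aldol.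

Step 6
Reactants: 12 (1S,2R)-1-[3,4-dimethoxy-5-(triisopropylsilyloxy)phenyl]-2-[2-fluoro-5-[(E)-prop-1-enyl]phenyl]propane-1,3-diol
Product: 13 (2R,3S)-3-[3,4-dimethoxy-5-(triisopropylsilyloxy)phenyl]-2-[2-fluoro-5-[(E)-prop-1-enyl]phenyl]-3-hydroxypropyl 4-methylbenzenesulfonate
Conditions: TsCl (1.1 equiv), Et3N, DMAP (cat.), CH2Cl2, 0 °C
Reagents that add atoms: 4-methylbenzenesulfonyl chloride, Cc1ccc(cc1)S(Cl)(=O)=O
Why: Selective sulfonylation of the primary hydroxyl of a 1,3-diol; the secondary benzylic hydroxyl is flanked by two aryl-bearing carbons and should react much more slowly.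

Step 7
Reactants: 13 (2R,3S)-3-[3,4-dimethoxy-5-(triisopropylsilyloxy)phenyl]-2-[2-fluoro-5-[(E)-prop-1-enyl]phenyl]-3-hydroxypropyl 4-methylbenzenesulfonate
Product: 14 (1S,2S)-1-[3,4-dimethoxy-5-(triisopropylsilyloxy)phenyl]-2-[2-fluoro-5-[(E)-prop-1-enyl]phenyl]propan-1-ol
Conditions: LiEt3BH (3 equiv), THF, 0 °C to rt
Reagents that add atoms: none
Why: SN2 hydride displacement of a primary tosylate by LiEt3BH turns CH2OTs into the future C3 methyl group; the aryl fluoride, the styrene and the silyl ether are not attacked and no stereocentre is involved.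

Step 8
Reactants: 14 (1S,2S)-1-[3,4-dimethoxy-5-(triisopropylsilyloxy)phenyl]-2-[2-fluoro-5-[(E)-prop-1-enyl]phenyl]propan-1-ol
Product: 19 (2S,3S)-2-[3,4-dimethoxy-5-(triisopropylsilyloxy)phenyl]-3-methyl-5-[(E)-prop-1-enyl]-2,3-dihydro-1-benzofuran-7-ol, via dilithiated fluoroarene 15 (not isolated), via aryne alkoxide 16 (not isolated), via 7-lithio dihydrobenzofuran 17 (not isolated), via lithium aryltrimethoxyborate 18 (not isolated)
Conditions: lithium 2,2,6,6-tetramethylpiperidide (LiTMP, 3.5 equiv), THF, −78 °C then −30 °C; B(OMe)3, −78 to 0 °C; 30% H2O2, aq NaHCO3, 0 °C to rt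
Reagents that add atoms: hydrogen peroxide, OO
Why: Proposed new method: LiTMP forms the lithium alkoxide and then removes the only hydrogen ortho to fluorine (the future C7–H) to give 15, which on warming loses LiF to the C7a≡C7 aryne 16; the tethered alkoxide attacks the near aryne carbon C7a in the ring plane (5-exo-dig closure of ring B, O1–C7a) and leaves the C7 aryllithium 17, which is borylated to 18 and oxidised with retention at carbon to the phenol. The closest known reaction types are the anionic benzyne cyclisation of tethered carbon nucleophiles from ortho-lithiated fluoroarenes with electrophilic quench of the new aryllithium, the aryne ring closure of 2-arylethoxides to dihydrobenzofurans ending in protonation, and amide-base aryne couplings in which the adduct aryllithium is trapped; the combination of an oxygen nucleophile with electrophilic trapping at the neighbouring carbon has not been shown on this substrate class. No stereocentre is formed, and C2 and C3 are untouched because the C2–O bond stays intact and neither centre carries a hydrogen that the amide can remove once the alkoxide exists. Site selectivity of metalation is needed and is secured by fluorine, the strongest acidifying group present, having a single ortho hydrogen. Regioselectivity of the alkoxide addition is needed and is secured by the tether, which reaches C7a through a five-membered ring but C7 only through a bridged one. The aryllithium 17 is a stronger base than LiTMP, so its survival rests on the slow proton transfer from the hindered amine at low temperature and on the excess of amide; the borate is therefore added cold as soon as the aryne is consumed. The propenyl group should survive because a hindered amide does not add to it, and the triisopropylsilyl ether should resist anionic silyl migration and the bicarbonate-buffered peroxide.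

Step 9
Reactants: 19 (2S,3S)-2-[3,4-dimethoxy-5-(triisopropylsilyloxy)phenyl]-3-methyl-5-[(E)-prop-1-enyl]-2,3-dihydro-1-benzofuran-7-ol
Product: 20 (2S,3S)-2-[3,4-dimethoxy-5-(triisopropylsilyloxy)phenyl]-7-methoxy-3-methyl-5-[(E)-prop-1-enyl]-2,3-dihydro-1-benzofuran
Conditions: MeI, K2CO3, acetone, 40 °C
Reagents that add atoms: iodomethane, CI
Why: Williamson ether synthesis on the only free phenol; anhydrous carbonate in acetone should leave the triisopropylsilyl ether in place.

Step 10
Reactants: 20 (2S,3S)-2-[3,4-dimethoxy-5-(triisopropylsilyloxy)phenyl]-7-methoxy-3-methyl-5-[(E)-prop-1-enyl]-2,3-dihydro-1-benzofuran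
Product: 21 2,3-dimethoxy-5-[(2S,3S)-7-methoxy-3-methyl-5-[(E)-prop-1-enyl]-2,3-dihydro-1-benzofuran-2-yl]phenol
Conditions: Bu4NF, THF, 0 °C
Reagents that add atoms: none
Why: Fluoride-induced cleavage of an aryl silyl ether, driven by Si–F bond formation; the styrene, the methyl ethers and the benzylic ether are untouched and no stereocentre is at risk.

## Compound list

1 | 2-(5-bromo-2-fluorophenyl)acetic acid | OC(=O)Cc1cc(Br)ccc1F | starting material
2 | potassium (E)-prop-1-enyltrifluoroborate | C/C=C/[B-](F)(F)F.[K+] | starting material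
3 | 2-[2-fluoro-5-[(E)-prop-1-enyl]phenyl]acetic acid | OC(=O)Cc1cc(/C=C/C)ccc1F | intermediate
4 | (S)-4-benzyl-1,3-oxazolidin-2-one | O=C1OC[C@H](Cc2ccccc2)N1 | starting material
5 | 2-[2-fluoro-5-[(E)-prop-1-enyl]phenyl]acetic 2,2-dimethylpropanoic anhydride | CC(C)(C)C(=O)OC(=O)Cc1cc(/C=C/C)ccc1F | intermediate (not isolated)
6 | (4S)-4-benzyl-3-[2-[2-fluoro-5-[(E)-prop-1-enyl]phenyl]acetyl]-1,3-oxazolidin-2-one | O=C1OC[C@H](Cc2ccccc2)N1C(=O)Cc3cc(/C=C/C)ccc3F | intermediate
7 | 3-hydroxy-4,5-dimethoxybenzaldehyde | O=Cc1cc(O)c(OC)c(OC)c1 | starting material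
8 | 3,4-dimethoxy-5-(triisopropylsilyloxy)benzaldehyde | O=Cc1cc(O[Si](C(C)C)(C(C)C)C(C)C)c(OC)c(OC)c1 | intermediate
9 | (4S)-4-benzyl-3-[(Z)-1-(dibutylboranyloxy)-2-[2-fluoro-5-[(E)-prop-1-enyl]phenyl]ethenyl]-1,3-oxazolidin-2-one (boron Z-enolate of 6) | O=C1OC[C@H](Cc2ccccc2)N1/C(OB(CCCC)CCCC)=C/c3cc(/C=C/C)ccc3F | intermediate (not isolated)
10 | (4S)-4-benzyl-3-[(2S,3S)-3-(dibutylboranyloxy)-3-[3,4-dimethoxy-5-(triisopropylsilyloxy)phenyl]-2-[2-fluoro-5-[(E)-prop-1-enyl]phenyl]propanoyl]-1,3-oxazolidin-2-one (boron aldolate) | O=C1OC[C@H](Cc2ccccc2)N1C(=O)[C@@H](c3cc(/C=C/C)ccc3F)[C@H](OB(CCCC)CCCC)c4cc(O[Si](C(C)C)(C(C)C)C(C)C)c(OC)c(OC)c4 | intermediate (not isolated)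
11 | (4S)-4-benzyl-3-[(2S,3S)-3-[3,4-dimethoxy-5-(triisopropylsilyloxy)phenyl]-2-[2-fluoro-5-[(E)-prop-1-enyl]phenyl]-3-hydroxypropanoyl]-1,3-oxazolidin-2-one | O=C1OC[C@H](Cc2ccccc2)N1C(=O)[C@@H](c3cc(/C=C/C)ccc3F)[C@H](O)c4cc(O[Si](C(C)C)(C(C)C)C(C)C)c(OC)c(OC)c4 | intermediate
12 | (1S,2R)-1-[3,4-dimethoxy-5-(triisopropylsilyloxy)phenyl]-2-[2-fluoro-5-[(E)-prop-1-enyl]phenyl]propane-1,3-diol | OC[C@@H](c1cc(/C=C/C)ccc1F)[C@H](O)c2cc(O[Si](C(C)C)(C(C)C)C(C)C)c(OC)c(OC)c2 | intermediate
13 | (2R,3S)-3-[3,4-dimethoxy-5-(triisopropylsilyloxy)phenyl]-2-[2-fluoro-5-[(E)-prop-1-enyl]phenyl]-3-hydroxypropyl 4-methylbenzenesulfonate | Cc1ccc(cc1)S(=O)(=O)OC[C@@H](c2cc(/C=C/C)ccc2F)[C@H](O)c3cc(O[Si](C(C)C)(C(C)C)C(C)C)c(OC)c(OC)c3 | intermediate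
14 | (1S,2S)-1-[3,4-dimethoxy-5-(triisopropylsilyloxy)phenyl]-2-[2-fluoro-5-[(E)-prop-1-enyl]phenyl]propan-1-ol | C/C=C/c1ccc(F)c(c1)[C@H](C)[C@@H](c1cc(O[Si](C(C)C)(C(C)C)C(C)C)c(OC)c(OC)c1)O | intermediate
15 | lithium (1S,2S)-1-[3,4-dimethoxy-5-(triisopropylsilyloxy)phenyl]-2-[2-fluoro-3-lithio-5-[(E)-prop-1-enyl]phenyl]propan-1-olate | C/C=C/c1cc([Li])c(F)c(c1)[C@H](C)[C@@H](c1cc(O[Si](C(C)C)(C(C)C)C(C)C)c(OC)c(OC)c1)O[Li] | intermediate (not isolated)
16 | lithium (1S,2S)-1-[3,4-dimethoxy-5-(triisopropylsilyloxy)phenyl]-2-[2,3-didehydro-5-[(E)-prop-1-enyl]phenyl]propan-1-olate (C7a≡C7 aryne) | C/C=C/C1=CC#CC(=C1)[C@H](C)[C@@H](c1cc(O[Si](C(C)C)(C(C)C)C(C)C)c(OC)c(OC)c1)O[Li] | intermediate (not isolated)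
17 | [(2S,3S)-2-[3,4-dimethoxy-5-(triisopropylsilyloxy)phenyl]-3-methyl-5-[(E)-prop-1-enyl]-2,3-dihydro-1-benzofuran-7-yl]lithium | C/C=C/c1cc([Li])c2c(c1)[C@H](C)[C@@H](c1cc(O[Si](C(C)C)(C(C)C)C(C)C)c(OC)c(OC)c1)O2 | intermediate (not isolated)
18 | lithium [(2S,3S)-2-[3,4-dimethoxy-5-(triisopropylsilyloxy)phenyl]-3-methyl-5-[(E)-prop-1-enyl]-2,3-dihydro-1-benzofuran-7-yl]trimethoxyborate | C/C=C/c1cc([B-](OC)(OC)OC)c2c(c1)[C@H](C)[C@@H](c1cc(O[Si](C(C)C)(C(C)C)C(C)C)c(OC)c(OC)c1)O2.[Li+] | intermediate (not isolated)
19 | (2S,3S)-2-[3,4-dimethoxy-5-(triisopropylsilyloxy)phenyl]-3-methyl-5-[(E)-prop-1-enyl]-2,3-dihydro-1-benzofuran-7-ol | C/C=C/c1cc(O)c2c(c1)[C@H](C)[C@@H](c1cc(O[Si](C(C)C)(C(C)C)C(C)C)c(OC)c(OC)c1)O2 | intermediate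
20 | (2S,3S)-2-[3,4-dimethoxy-5-(triisopropylsilyloxy)phenyl]-7-methoxy-3-methyl-5-[(E)-prop-1-enyl]-2,3-dihydro-1-benzofuran | C/C=C/c1cc(OC)c2c(c1)[C@H](C)[C@@H](c1cc(O[Si](C(C)C)(C(C)C)C(C)C)c(OC)c(OC)c1)O2 | intermediate
21 | 2,3-dimethoxy-5-[(2S,3S)-7-methoxy-3-methyl-5-[(E)-prop-1-enyl]-2,3-dihydro-1-benzofuran-2-yl]phenol | C/C=C/c1cc(OC)c2c(c1)[C@H](C)[C@@H](c1cc(O)c(OC)c(OC)c1)O2 | target

## Step count and least certain steps

Total: 10 steps. Longest linear sequence: 9 steps (steps 1, 2 and 4 to 10, from acid 1); step 3 is a one-step side branch from 7.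

**Step 8 (key step, proposed new method).** The most likely failure is proton transfer from 2,2,6,6-tetramethylpiperidine to the C7 aryllithium before the borate arrives. The aryllithium next to an ether oxygen is the stronger base, so ring closure would then occur without oxygenation at C7. Lesser risks are addition of the amide to the aryne and allylic deprotonation of the propenyl methyl group while the mixture is warmed. The fallback uses known chemistry and sets out from 14. The same amide-mediated aryne ring closure is run with a proton quench, which is the established outcome for tethered alkoxides, to give (2S,3S)-2-[3,4-dimethoxy-5-(triisopropylsilyloxy)phenyl]-3-methyl-5-[(E)-prop-1-enyl]-2,3-dihydro-1-benzofuran F1. Iridium-catalysed aromatic C–H borylation ([Ir(OMe)(cod)]2, 4,4'-di-tert-butyl-2,2'-bipyridine, B2pin2) is then expected to select C7: it is the only aryl C–H with an unsubstituted neighbour on one side and a ring-tied oxygen on the other, C4 and C6 flank the propenyl group, and both ring C hydrogens lie between two substituents. This gives 2-[(2S,3S)-2-[3,4-dimethoxy-5-(triisopropylsilyloxy)phenyl]-3-methyl-5-[(E)-prop-1-enyl]-2,3-dihydro-1-benzofuran-7-yl]-4,4,5,5-tetramethyl-1,3,2-dioxaborolane F2. Oxidation with NaBO3·4H2O returns to the route at 19.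

**Step 4.** Slow addition to the electron-rich aldehyde, together with epimerisation or retro-aldol at the acidic α-aryl centre during the basic peroxide work-up, could erode the diastereomeric purity. The fallback changes the auxiliary, the enolate metal and the cleavage, and sets out from acid 3. Coupling with (S)-4-benzyl-1,3-thiazolidine-2-thione (carbodiimide, DMAP) gives (4S)-4-benzyl-3-[2-[2-fluoro-5-[(E)-prop-1-enyl]phenyl]acetyl]-1,3-thiazolidine-2-thione F3. Its titanium enolate (TiCl4, excess amine base, the protocol known to give the same syn sense) adds to 8 to give (4S)-4-benzyl-3-[(2S,3S)-3-[3,4-dimethoxy-5-(triisopropylsilyloxy)phenyl]-2-[2-fluoro-5-[(E)-prop-1-enyl]phenyl]-3-hydroxypropanoyl]-1,3-thiazolidine-2-thione F4, with no oxidative work-up. NaBH4 cleaves the auxiliary directly and returns to the route at diol 12.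

**Step 7.** The neighbouring alkoxide could displace the tosylate to form an oxetane, or base could eliminate across the acidic benzylic C–H, instead of hydride displacement. The fallback replaces the ionic reduction by a radical one and sets out from 13. Finkelstein exchange (NaI, acetone) gives (1S,2S)-1-[3,4-dimethoxy-5-(triisopropylsilyloxy)phenyl]-2-[2-fluoro-5-[(E)-prop-1-enyl]phenyl]-3-iodopropan-1-ol F5. Radical deiodination (Bu3SnH, AIBN, toluene, 80 °C, high hydride concentration to outrun 1,2-aryl shift) returns to the route at 14.

**Step 9.** Loss of the silyl group under the carbonate conditions would be followed by methylation of the ring C oxygen. The fallback is a Mitsunobu etherification of 19 with methanol (PPh3, diisopropyl azodicarboxylate, THF) under neutral conditions, which returns to the route at 20 and makes no new compound (F0).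

## Further compounds

F1 | step 8 | (2S,3S)-2-[3,4-dimethoxy-5-(triisopropylsilyloxy)phenyl]-3-methyl-5-[(E)-prop-1-enyl]-2,3-dihydro-1-benzofuran | C/C=C/c1ccc2c(c1)[C@H](C)[C@@H](c1cc(O[Si](C(C)C)(C(C)C)C(C)C)c(OC)c(OC)c1)O2
F2 | step 8 | 2-[(2S,3S)-2-[3,4-dimethoxy-5-(triisopropylsilyloxy)phenyl]-3-methyl-5-[(E)-prop-1-enyl]-2,3-dihydro-1-benzofuran-7-yl]-4,4,5,5-tetramethyl-1,3,2-dioxaborolane | C/C=C/c1cc(B3OC(C)(C)C(C)(C)O3)c2c(c1)[C@H](C)[C@@H](c1cc(O[Si](C(C)C)(C(C)C)C(C)C)c(OC)c(OC)c1)O2
F3 | step 4 | (4S)-4-benzyl-3-[2-[2-fluoro-5-[(E)-prop-1-enyl]phenyl]acetyl]-1,3-thiazolidine-2-thione | S=C1SC[C@H](Cc2ccccc2)N1C(=O)Cc3cc(/C=C/C)ccc3F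
F4 | step 4 | (4S)-4-benzyl-3-[(2S,3S)-3-[3,4-dimethoxy-5-(triisopropylsilyloxy)phenyl]-2-[2-fluoro-5-[(E)-prop-1-enyl]phenyl]-3-hydroxypropanoyl]-1,3-thiazolidine-2-thione | S=C1SC[C@H](Cc2ccccc2)N1C(=O)[C@@H](c3cc(/C=C/C)ccc3F)[C@H](O)c4cc(O[Si](C(C)C)(C(C)C)C(C)C)c(OC)c(OC)c4
F5 | step 7 | (1S,2S)-1-[3,4-dimethoxy-5-(triisopropylsilyloxy)phenyl]-2-[2-fluoro-5-[(E)-prop-1-enyl]phenyl]-3-iodopropan-1-ol | IC[C@@H](c1cc(/C=C/C)ccc1F)[C@H](O)c2cc(O[Si](C(C)C)(C(C)C)C(C)C)c(OC)c(OC)c2
F0 | step 9 | none | none
A1 | alternative 1 | methyl 2-[5-bromo-2-[[3-(tert-butyldimethylsilyloxy)-4,5-dimethoxyphenyl]methoxy]-3-methoxyphenyl]-2-diazoacetate | COC(=O)C(=[N+]=[N-])c1cc(Br)cc(OC)c1OCc1cc(O[Si](C)(C)C(C)(C)C)c(OC)c(OC)c1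
A2 | alternative 1 | methyl (2S,3R)-5-bromo-2-[3-(tert-butyldimethylsilyloxy)-4,5-dimethoxyphenyl]-7-methoxy-2,3-dihydro-1-benzofuran-3-carboxylate (cis) | Brc1cc(OC)c2c(c1)[C@@H](C(=O)OC)[C@@H](c1cc(O[Si](C)(C)C(C)(C)C)c(OC)c(OC)c1)O2
A3 | alternative 2 | (2S)-2-[5-bromo-3-methoxy-2-(methoxymethoxy)phenyl]-1-[3,4-dimethoxy-5-(methoxymethoxy)phenyl]propan-1-ol (either carbinol epimer) | Brc1cc(OC)c(OCOC)c(c1)[C@H](C)C(O)c1cc(OCOC)c(OC)c(OC)c1
A4 | alternative 2 | 5-[(2S,3S)-5-bromo-7-methoxy-3-methyl-2,3-dihydro-1-benzofuran-2-yl]-2,3-dimethoxyphenol | Brc1cc(OC)c2c(c1)[C@H](C)[C@@H](c1cc(O)c(OC)c(OC)c1)O2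
A5 | alternative 3 | 4-[(1S)-1-[3-(tert-butyldimethylsilyloxy)-4,5-dimethoxyphenyl]prop-2-enoxy]-3-iodo-5-methoxybenzaldehyde | O=Cc1cc(OC)c(O[C@@H](C=C)c2cc(O[Si](C)(C)C(C)(C)C)c(OC)c(OC)c2)c(I)c1
A6 | alternative 3 | (2S,3S)-2-[3-(tert-butyldimethylsilyloxy)-4,5-dimethoxyphenyl]-7-methoxy-3-methyl-2,3-dihydro-1-benzofuran-5-carbaldehyde | O=Cc1cc(OC)c2c(c1)[C@H](C)[C@@H](c1cc(O[Si](C)(C)C(C)(C)C)c(OC)c(OC)c1)O2
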